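**Plan**

- Numbering used throughout: ring C1 (bears the side chain), C2 (OH), C3–C4 (epoxide, methyl on C4), C5 (C=O), C6 (OAc); chain C7(=C8H2)–C9(O-angeloyl)–C10H2–C11H=C12Me2.
- Enabling feature: C8=C7–C1–C2–OH is a homoallylic alcohol whose carbons C1 and C2 are adjacent and trans in the six-membered ring C1–C6, which is the product pattern of a type 1 carbonyl-ene cyclization.
- Retrosynthesis: the C3–C4 epoxide oxygen is removed first; then ring bond C1–C2 is cut (retro-ene, one hydrogen returns to C8) to give an acyclic (Z)-4-oxo-2-enal; its C2 and C5 carbonyls are folded back into a 3-methylfuran; then C6–C1, the two ester C–O bonds, C7–C8 with C1–I, and the C9–alkyne bond are cut.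
- Forward: the C7–C12 chain is built and angeloylated, joined to the furan aldehyde at C6–C1, the furan is opened, the only ring (carbocycle C1–C6) closes in the ene step, and the epoxide is added last.
- Stereochemistry: C9 from a Ru-catalysed asymmetric transfer hydrogenation; C6 from a ligand-controlled CrCl2/NiCl2 coupling; C1 and C2 from C6 in the ene step; C3/C4 from a C5–OH-directed epoxidation after a Luche reduction steered by C6; the (Z)-alkenes from angelic acid, an anti-carbomagnesiation and the furan ring.

Key step: step 10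

Assumption: the (S,S)-Ru complex of step 3 is taken as the enantiomer that leads to (9S); if the sense of induction is opposite, the mirror-image catalyst is used and nothing else changes. For the sulfonamide ligand of step 7, the enantiomer that leads to (6R) is chosen by trial.

**Route**

Step 1
Reactants: 1 4-methylpent-3-enoic acid
Product: 3 N-methoxy-N,4-dimethylpent-3-enamide, via acyl imidazolide 2 (not isolated)
Conditions: 1,1'-carbonyldiimidazole (CDI), CH2Cl2, 0 °C → rt; then MeNH(OMe)·HCl, rt
Reagents that add atoms: N,O-dimethylhydroxylamine hydrochloride, CNOC.Cl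
Why: CDI activation followed by aminolysis is a standard Weinreb amide synthesis, and its near-neutral conditions should leave the β,γ-double bond out of conjugation.

Step 2
Reactants: 3 N-methoxy-N,4-dimethylpent-3-enamide; 4 ethynyltrimethylsilane
Product: 7 6-methyl-1-(trimethylsilyl)hept-5-en-1-yn-3-one, via lithium (trimethylsilyl)acetylide 5 (not isolated), via lithium hemiaminal adduct 6 (not isolated)
Conditions: 4, nBuLi, THF, −78 °C; then 3, −78 → −20 °C; then AcOH, −78 °C
Reagents that add atoms: none
Why: Weinreb ketone synthesis, in which the acetylide adds once because the N-methoxy chelate 6 persists until the cold acetic acid quench, which should release the β,γ-unsaturated ynone without isomerisation into conjugation.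

Step 3
Reactants: 7 6-methyl-1-(trimethylsilyl)hept-5-en-1-yn-3-one
Product: 8 (3S)-6-methyl-1-(trimethylsilyl)hept-5-en-1-yn-3-ol
Conditions: Ru(p-cymene)[(S,S)-TsNCH(Ph)CH(Ph)NH] (1 mol%), iPrOH, rt
Reagents that add atoms: none
Why: Noyori asymmetric transfer hydrogenation of an alkynyl ketone, in which the Ru–H/N–H catalyst delivers hydride with the alkynyl group in the place an aryl group normally takes, so the (S,S)-complex should give the (S)-carbinol (C9) while base-free isopropanol spares the triple bond and the acidic CH2.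

Step 4
Reactants: 8 (3S)-6-methyl-1-(trimethylsilyl)hept-5-en-1-yn-3-ol
Product: 9 (3S)-6-methylhept-5-en-1-yn-3-ol
Conditions: K2CO3 (cat.), MeOH, 0 °C → rt
Reagents that add atoms: none
Why: carbonate-catalysed methanolysis of the C(sp)–Si bond (protodesilylation of a silylalkyne) frees the terminal alkyne and does not touch the carbinol centre.

Step 5
Reactants: 9 (3S)-6-methylhept-5-en-1-yn-3-ol
Product: 11 (1Z,3S)-1-iodo-2,6-dimethylhepta-1,5-dien-3-ol, via alkenylmagnesium alkoxide 10 (not isolated)
Conditions: MeMgBr (3.5 equiv), CuI (10 mol%), THF, −10 °C → rt; then I2, −78 → 0 °C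
Reagents that add atoms: methylmagnesium bromide, C[Mg]Br; iodine, II
Why: hydroxyl-directed copper-catalysed anti-carbomagnesiation of the propargylic alkoxide puts methyl (C8) on the internal carbon and magnesium on the terminal carbon in a five-membered chelate, and iodinolysis with retention should give the (Z)-iodoalkene with iodine cis to the carbinol carbon.

Step 6
Reactants: 11 (1Z,3S)-1-iodo-2,6-dimethylhepta-1,5-dien-3-ol; 12 angelic acid
Product: 14 (1Z,3S)-1-iodo-2,6-dimethylhepta-1,5-dien-3-yl (Z)-2-methylbut-2-enoate, via mixed anhydride 13 (not isolated)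
Conditions: 12, 2,4,6-Cl3C6H2COCl, Et3N, toluene, rt; then 11, 80 °C
Reagents that add atoms: none
Why: Yamaguchi esterification through the mixed anhydride without a nucleophilic acyl-transfer catalyst is the established way to transfer an angeloyl group without isomerisation to the tiglate, the alcohol attacking the unhindered angeloyl carbonyl with retention at C9.

Step 7
Reactants: 14 (1Z,3S)-1-iodo-2,6-dimethylhepta-1,5-dien-3-yl (Z)-2-methylbut-2-enoate; 15 3-methylfuran-2-carbaldehyde
Product: 16 (1R,2Z,4S)-1-hydroxy-3,7-dimethyl-1-(3-methylfuran-2-yl)octa-2,6-dien-4-yl (Z)-2-methylbut-2-enoate [(6R,9S) in target numbering]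
Conditions: CrCl2 (3 equiv), chiral N-[2-(4-isopropyl-4,5-dihydrooxazol-2-yl)-6-methylphenyl]methanesulfonamide of the sense that gives (6R)-16, Et3N, THF, rt; then NiCl2 (cat.), 15, 14, rt
Reagents that add atoms: none
Why: Nozaki–Hiyama–Kishi alkenylation, in which zerovalent nickel inserts into the C–I bond with retention of the (Z) geometry, the alkenyl trivalent chromium species tolerates both esters, and addition to the aldehyde inside the chiral sulfonamide–chromium complex should set C6 as R by reagent control.

Step 8
Reactants: 16 furyl carbinol (6R,9S)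
Product: 17 (1R,2Z,4S)-1-acetoxy-3,7-dimethyl-1-(3-methylfuran-2-yl)octa-2,6-dien-4-yl (Z)-2-methylbut-2-enoate
Conditions: Ac2O, pyridine, DMAP (cat.), CH2Cl2, 0 °C
Reagents that add atoms: acetic anhydride, CC(=O)OC(C)=O
Why: DMAP-catalysed acylation proceeds with retention at C6, installs the C6 acetate of the target and, by capping the furfuryl hydroxyl, prevents Achmatowicz ring expansion in the next step.

Step 9
Reactants: 17 furyl acetate (6R,9S)
Product: 18 (2Z,5R,6Z,8S)-5-acetoxy-3,7,11-trimethyl-8-{[(Z)-2-methylbut-2-enoyl]oxy}-4-oxododeca-2,6,10-trienal [acyclic (Z)-4-oxo-2-enal; C2 aldehyde, C5 ketone]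
Conditions: NBS (1.0 equiv), NaHCO3, acetone/H2O, −20 °C
Reagents that add atoms: water, O
Why: oxidative furan ring opening, in which NBS brominates the free α-carbon, water adds to the substituted α-carbon and loss of HBr opens the dihydrofuran to the cis-ene-dicarbonyl with the (Z)-C3=C4 geometry of the ring, the furan being the most nucleophilic π-system so that one equivalent at low temperature should spare the other alkenes and C6.

Step 10
Reactants: 18 acyclic (Z)-4-oxo-2-enal (6R,9S)
Product: 20 (1S,2R,6R,9S)-6-acetoxy-2-hydroxy-4-methyl-5-oxocyclohex-3-enyl compound [4-hydroxy-2-methylcyclohex-2-enone; C6–OAc / C1 chain / C2–OH all trans; chain = (3S)-3-angeloyloxy-6-methylhepta-1,5-dien-2-yl], via aluminium alkoxide 19 (not isolated)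
Conditions: Me2AlCl (2.5 equiv), CH2Cl2, −78 → −40 °C; then H2O, 0 °C
Reagents that add atoms: none
Why: Me2AlCl binds the aldehyde, which conjugation through the (Z)-C3=C4 bond to the C5 ketone makes a strong enophile, and C1 of the trisubstituted C1=C7 alkene bonds to C2 while a hydrogen of the C8 methyl passes to the aldehyde oxygen in one asynchronous six-centre step, after which the alcohol–aluminium complex loses methane to give the non-acidic alkoxide 19. The closest known reaction is the Lewis-acid-promoted type 1 intramolecular carbonyl-ene cyclization of 6-enals such as citronellal to isopulegol. The carbocycle C1–C6 closes by 6-exo-trig attack on the aldehyde carbon through a half-chair in which C3, C4 and C5 are planar and the C1=C7 bond stays outside the ring. C1 is set by allylic 1,3-strain: C9, cis to C6 on the (Z)-alkene, holds the C6–H in the alkene plane, so the tether reaches C1 only from the face opposite the acetate and C6–OAc and the C1 substituent become trans-diequatorial. C2 is set by the ene geometry, since only an equatorial aluminium-bound oxygen lies beside the C8 methyl (trans to C6), which gives the trans C1/C2 relation and the C7=C8 methylene. The step needs attack of C1 on the aldehyde carbon, hydrogen transfer from C8 and not from C9, and the trans,trans triad; the first is secured by ring size (bonding of C1 to C3 or C4 would be a 5-endo or a four-membered closure), the second by the position of C9 away from the oxygen and by its acyloxy group, the third by the (Z) geometry of both double bonds and the equatorial C6 acetate.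

Step 11
Reactants: 20 ene product (1S,2R,6R,9S)
Product: 21 C2 triethylsilyl ether of 20 [(1R,2R,6R,9S); the descriptor at C1 changes by priority only]
Conditions: TESCl, imidazole, DMF, 0 °C
Reagents that add atoms: chlorotriethylsilane, CC[Si](Cl)(CC)CC
Why: silyl ether formation at the only free hydroxyl masks C2–OH so that C5–OH alone directs the later epoxidation and only C5 is touched by the later oxidation.

Step 12
Reactants: 21 silyl ether enone
Product: 22 (1R,2R,5R,6R,9S)-cyclohex-3-en-5-ol [C5–OH trans to C6–OAc, cis to the C1 chain]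
Conditions: NaBH4, CeCl3·7H2O, MeOH, −78 °C
Reagents that add atoms: none
Why: Luche reduction gives clean 1,2-reduction of the enone, and axial hydride delivery to the half-chair with three equatorial substituents should place the new C5–OH equatorial and trans to C6–OAc, the esters being inert at −78 °C.

Step 13
Reactants: 22 allylic alcohol
Product: 23 (1R,2S,3R,4S,5S,6R,9S)-3,4-epoxy alcohol [epoxide cis to C5–OH, trans to C2–OSiEt3]
Conditions: VO(acac)2 (5 mol%), tBuOOH (decane), CH2Cl2, 0 °C → rt
Reagents that add atoms: tert-butyl hydroperoxide, CC(C)(C)OO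
Why: hydroxyl-directed vanadium-catalysed epoxidation of a cyclic allylic alcohol delivers oxygen to the face of C3=C4 that C5–OH occupies, which is also the face anti to the C2 silyl ether, setting C3 and C4, while the other alkenes lack an allylic hydroxyl and react far more slowly (any enone formed by over-oxidation is 21 and can be recycled).

Step 14
Reactants: 23 epoxy alcohol
Product: 24 (1R,2S,3R,4R,6R,9S)-epoxy ketone triethylsilyl ether
Conditions: Dess–Martin periodinane, pyridine, CH2Cl2, 0 °C → rt
Reagents that add atoms: none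
Why: Dess–Martin oxidation returns the C5 ketone under buffered, non-basic conditions that should neither epimerise C6 nor open the epoxide.

Step 15
Reactants: 24 epoxy ketone triethylsilyl ether
Product: 25 target CNP0272666.1 [(1S,2S,3R,4R,6R,9S)]
Conditions: HF·pyridine, pyridine, THF, 0 °C
Reagents that add atoms: none
Why: buffered HF·pyridine cleaves the triethylsilyl ether (fluoride-mediated desilylation) without base, so the acetate, the angelate and the α,β-epoxy ketone should survive.

**Compound list**

1 | 4-methylpent-3-enoic acid | CC(C)=CCC(=O)O | starting material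
2 | 1-(4-methylpent-3-enoyl)imidazole | CC(C)=CCC(=O)n1ccnc1 | intermediate (not isolated)
3 | N-methoxy-N,4-dimethylpent-3-enamide | CC(C)=CCC(=O)N(C)OC | intermediate
4 | ethynyltrimethylsilane | C#C[Si](C)(C)C | starting material
5 | lithium (trimethylsilyl)acetylide | [Li]C#C[Si](C)(C)C | intermediate (not isolated)
6 | lithium alkoxide of the N-methoxy-N-methyl hemiaminal from 3 and 5 | CC(C)=CCC(O[Li])(N(C)OC)C#C[Si](C)(C)C | intermediate (not isolated)
7 | 6-methyl-1-(trimethylsilyl)hept-5-en-1-yn-3-one | CC(C)=CCC(=O)C#C[Si](C)(C)C | intermediate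
8 | (3S)-6-methyl-1-(trimethylsilyl)hept-5-en-1-yn-3-ol | C[Si](C)(C)C#C[C@H](CC=C(C)C)O | intermediate
9 | (3S)-6-methylhept-5-en-1-yn-3-ol | C#C[C@H](CC=C(C)C)O | intermediate
10 | bromomagnesium (1Z,3S)-1-(bromomagnesio)-2,6-dimethylhepta-1,5-dien-3-olate | Br[Mg]/C=C(/C)[C@H](CC=C(C)C)O[Mg]Br | intermediate (not isolated)
11 | (1Z,3S)-1-iodo-2,6-dimethylhepta-1,5-dien-3-ol | I/C=C(/C)[C@H](CC=C(C)C)O | intermediate
12 | angelic acid, (Z)-2-methylbut-2-enoic acid | C/C=C(/C)C(=O)O | starting material
13 | (Z)-2-methylbut-2-enoic 2,4,6-trichlorobenzoic anhydride | C/C=C(/C)C(=O)OC(=O)c1c(Cl)cc(Cl)cc1Cl | intermediate (not isolated)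
14 | (1Z,3S)-1-iodo-2,6-dimethylhepta-1,5-dien-3-yl (Z)-2-methylbut-2-enoate | I/C=C(/C)[C@H](CC=C(C)C)OC(=O)/C(C)=C\C | intermediate
15 | 3-methylfuran-2-carbaldehyde | Cc1ccoc1C=O | starting material
16 | (1R,2Z,4S)-1-hydroxy-3,7-dimethyl-1-(3-methylfuran-2-yl)octa-2,6-dien-4-yl (Z)-2-methylbut-2-enoate | Cc1ccoc1[C@H](O)/C=C(/C)[C@H](CC=C(C)C)OC(=O)/C(C)=C\C | intermediate
17 | (1R,2Z,4S)-1-acetoxy-3,7-dimethyl-1-(3-methylfuran-2-yl)octa-2,6-dien-4-yl (Z)-2-methylbut-2-enoate | Cc1ccoc1[C@H](OC(C)=O)/C=C(/C)[C@H](CC=C(C)C)OC(=O)/C(C)=C\C | intermediate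
18 | (2Z,5R,6Z,8S)-5-acetoxy-3,7,11-trimethyl-8-{[(Z)-2-methylbut-2-enoyl]oxy}-4-oxododeca-2,6,10-trienal (ene precursor) | C/C(=C/[C@@H](OC(C)=O)C(=O)/C(C)=C\C=O)[C@H](CC=C(C)C)OC(=O)/C(C)=C\C | intermediate
19 | chloro(methyl)aluminium C2-alkoxide of 20 | C=C([C@H]1[C@H](O[Al](C)Cl)C=C(C)C(=O)[C@@H]1OC(C)=O)[C@H](CC=C(C)C)OC(=O)/C(C)=C\C | intermediate (not isolated)
20 | (1S,2R,6R,9S) ene product: 6-acetoxy-4-hydroxy-2-methylcyclohex-2-enone (enone numbering) carrying at C1 the (3S)-3-angeloyloxy-6-methylhepta-1,5-dien-2-yl chain, OAc/chain/OH all trans | C=C([C@H]1[C@H](O)C=C(C)C(=O)[C@@H]1OC(C)=O)[C@H](CC=C(C)C)OC(=O)/C(C)=C\C | intermediate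
21 | (1R,2R,6R,9S) C2 triethylsilyl ether of 20 | C=C([C@H]1[C@H](O[Si](CC)(CC)CC)C=C(C)C(=O)[C@@H]1OC(C)=O)[C@H](CC=C(C)C)OC(=O)/C(C)=C\C | intermediate
22 | (1R,2R,5R,6R,9S) allylic alcohol, C5–OH trans to C6–OAc | C=C([C@H]1[C@H](O[Si](CC)(CC)CC)C=C(C)[C@@H](O)[C@@H]1OC(C)=O)[C@H](CC=C(C)C)OC(=O)/C(C)=C\C | intermediate
23 | (1R,2S,3R,4S,5S,6R,9S) 3,4-epoxy alcohol, epoxide cis to C5–OH | C=C([C@H]1[C@H](O[Si](CC)(CC)CC)[C@H]2O[C@@]2(C)[C@@H](O)[C@@H]1OC(C)=O)[C@H](CC=C(C)C)OC(=O)/C(C)=C\C | intermediate
24 | (1R,2S,3R,4R,6R,9S) epoxy ketone, C2 triethylsilyl ether of the target | C=C([C@H]1[C@H](O[Si](CC)(CC)CC)[C@H]2O[C@@]2(C)C(=O)[C@@H]1OC(C)=O)[C@H](CC=C(C)C)OC(=O)/C(C)=C\C | intermediate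
25 | CNP0272666.1, (1S,2S,3R,4R,6R,9S) | C=C([C@H]1[C@H](O)[C@H]2O[C@@]2(C)C(=O)[C@@H]1OC(C)=O)[C@H](CC=C(C)C)OC(=O)/C(C)=C\C | target

**Step count and risks**

Total steps: 15. Longest linear sequence: 15 steps (1 → 25); 4, 12 and 15 enter as single building blocks.

Steps most likely to fail:

1. Step 10. The Lewis acid may isomerise the (Z)-ene-dicarbonyl to the (E)-form before ring closure, the cationic character at C7 may be captured by the neighbouring angelate carbonyl instead of being quenched by hydrogen transfer from C8, or methyl may be transferred from aluminium to the aldehyde. The fallback sets out from 9 and comes back at 20; it replaces the ene component by an allylsilane, so that the same C1–C2 bond forms by an intramolecular Hosomi–Sakurai allylation that needs no hydrogen transfer and uses a far more nucleophilic alkene. Alkynol 9 is treated with Me3SiCH2MgCl and CuI (cat.) in THF, and the resulting silylmethyl alkenylmagnesium alkoxide F1 is quenched with I2 to give the silylmethyl iodoalkenol F2. Yamaguchi angeloylation as in step 6 gives the angelate F3, CrCl2/NiCl2 coupling with 15 as in step 7 gives the furyl carbinol F4, and acetylation gives the furyl acetate F5. Because an allylsilane would not survive NBS, the furan is opened by sensitised photooxygenation (O2, tetraphenylporphyrin, hν, CH2Cl2, −78 °C) to the furan endoperoxide F6, which Me2S reduces to the silylmethyl (Z)-keto-enal F7. BF3·OEt2 in CH2Cl2 at −78 °C should then close the carbocycle through the same half-chair, the silyl group leaving from C8 to give the C7=C8 methylene, and 20 is reached directly.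

2. Step 9. Bromohydrin formation at the prenyl alkene may compete once the furan is consumed, and the (Z)-keto-enal may isomerise to the (E)-isomer, which cannot cyclise, during reaction or work-up. The fallback sets out from 17 and comes back at 18: singlet-oxygen [4+2] cycloaddition (O2, tetraphenylporphyrin, hν, CH2Cl2, −78 °C), for which a furan reacts much faster than a trisubstituted alkene, gives the bicyclic endoperoxide F8, and reduction with Me2S at −78 °C opens it to 18 under neutral, halogen-free conditions.

3. Step 7. Facial selectivity at C6 may be poor, because the chiral chromium complex has to discriminate the faces of a heteroaromatic aldehyde and the only stereocentre of 14 is too remote to help. The fallback sets out from 14 and 15 and comes back at 16: the coupling is run without the chiral ligand (CrCl2, NiCl2 cat., DMSO) to give 16 together with its (6S)-epimer F9. A Sharpless kinetic resolution of the 2-furylcarbinol (Ti(OiPr)4, L-(+)-diisopropyl tartrate, tBuOOH, CH2Cl2, −20 °C; the tartrate enantiomer is the one that consumes the (6S)-carbinol) then oxidises F9 to the Achmatowicz pyranone F10 and leaves 16, which is separated and carried on. The (Z)-substituted allylic alkene is a poor substrate for the titanium–tartrate reagent, so the furan is the reacting site.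

**Further compounds**

F1 | step 10 | bromomagnesium (3S)-1-(bromomagnesio)-6-methyl-2-[(trimethylsilyl)methyl]hepta-1,5-dien-3-olate, Mg cis to C3 | Br[Mg]/C=C(/C[Si](C)(C)C)[C@H](CC=C(C)C)O[Mg]Br
F2 | step 10 | (3S)-1-iodo-6-methyl-2-[(trimethylsilyl)methyl]hepta-1,5-dien-3-ol, iodine cis to C3 | I/C=C(/C[Si](C)(C)C)[C@H](CC=C(C)C)O
F3 | step 10 | (Z)-2-methylbut-2-enoate (angelate) of F2 | I/C=C(/C[Si](C)(C)C)[C@H](CC=C(C)C)OC(=O)/C(C)=C\C
F4 | step 10 | (6R,9S) furyl carbinol with CH2SiMe3 at C8 | Cc1ccoc1[C@H](O)/C=C(/C[Si](C)(C)C)[C@H](CC=C(C)C)OC(=O)/C(C)=C\C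
F5 | step 10 | C6 acetate of F4 | Cc1ccoc1[C@H](OC(C)=O)/C=C(/C[Si](C)(C)C)[C@H](CC=C(C)C)OC(=O)/C(C)=C\C
F6 | step 10 | 2,3,7-trioxabicyclo[2.2.1]hept-5-ene endoperoxide of F5 | CC1=CC2OOC1(O2)[C@H](OC(C)=O)/C=C(/C[Si](C)(C)C)[C@H](CC=C(C)C)OC(=O)/C(C)=C\C
F7 | step 10 | (Z)-4-oxo-2-enal with CH2SiMe3 at C8 (allylsilane analogue of 18) | C[Si](C)(C)C/C(=C/[C@@H](OC(C)=O)C(=O)/C(C)=C\C=O)[C@H](CC=C(C)C)OC(=O)/C(C)=C\C
F8 | step 9 | 2,3,7-trioxabicyclo[2.2.1]hept-5-ene endoperoxide of 17 | CC1=CC2OOC1(O2)[C@H](OC(C)=O)/C=C(/C)[C@H](CC=C(C)C)OC(=O)/C(C)=C\C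
F9 | step 7 | (6S)-epimer of 16 | Cc1ccoc1[C@@H](O)/C=C(/C)[C@H](CC=C(C)C)OC(=O)/C(C)=C\C
F10 | step 7 | 6-hydroxy-4-methyl-2H-pyran-3(6H)-one from F9, alkenyl chain at C2 of the pyranone | CC1=CC(O)O[C@@H](/C=C(/C)[C@H](CC=C(C)C)OC(=O)/C(C)=C\C)C1=O
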